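**Strategy.** The decalin is disconnected across the C5–C10 ring-fusion bond and the C6–C7 bond. Ring B, whose exocyclic C8=C12 methylene sits next to the C9 carbinyl carbon, is read as the protodesilylated form of an allylsilane cyclohexene. One thermal intramolecular Diels–Alder reaction of an acyclic triene therefore closes rings A and B together and sets the quaternary C10, C5 and their trans relationship. The precursor carries a Z-configured 2-(trimethylsilylmethyl)diene (C7=C8–C9=C10), a four-atom keto tether (C1–C4) and, on the preformed quaternary C4, an E-vinyl sulfone (C5=C6) whose sulfonyl group is removed later.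

Key step: step 6

Numbering used throughout (terpenoid style): C1–C5 and C10 form ring A, C5–C10 form ring B; C11 is the CH2O carbon on C9, C12 the exocyclic carbon on C8, C18 the methyl and C19 the oxygenated carbon on C4, C20 the methyl on C10.

The cinchona-derived catalyst of step 5 is the pseudoenantiomer that delivers (S)-13; the sense is to be established on the first run.

Step 1
Reactants: 1 but-2-yn-1-ol; 2 (2-bromoprop-2-en-1-yl)trimethylsilane
Product: 5 (2Z)-3-iodo-2-[3-(trimethylsilyl)prop-1-en-2-yl]but-2-en-1-ol, via vinyl Grignard reagent 3 (not isolated), via magnesium chelate 4 (not isolated)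
Conditions: 2 (3 equiv), Mg, THF, 45 °C; 1 predeprotonated with i-PrMgCl (1 equiv); THF–toluene, 80 °C; then I2, −78 °C; aq. NH4Cl
Reagents that add atoms: iodine, II
Why: Magnesium-mediated anti-carbomagnesiation of a propargylic alkoxide puts the vinyl group on the alkyne carbon next to the carbinol and holds the new C–Mg bond cis to CH2O in a five-membered chelate, and iodinolysis with retention should give the Z iodide with the methyl cis to the silylallyl group.

Step 2
Reactants: 5 (2Z)-3-iodo-2-[3-(trimethylsilyl)prop-1-en-2-yl]but-2-en-1-ol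
Product: 6 tert-butyl{[(2Z)-3-iodo-2-[3-(trimethylsilyl)prop-1-en-2-yl]but-2-en-1-yl]oxy}dimethylsilane
Conditions: TBSCl, imidazole, DMF, 0 °C to rt
Reagents that add atoms: tert-butyl(chloro)dimethylsilane (TBSCl), CC(C)(C)[Si](C)(C)Cl
Why: Routine silylation of a primary allylic alcohol, which shields O11 from the bases of steps 4 and 5 and is removed in the same flask as the allylsilane in step 9.

Step 3
Reactants: 6 the silyl ether of step 2; 7 (3-ethoxy-3-oxopropyl)zinc bromide
Product: 8 ethyl (4Z)-5-({[tert-butyl(dimethyl)silyl]oxy}methyl)-4-methyl-6-[(trimethylsilyl)methyl]hepta-4,6-dienoate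
Conditions: Pd(OAc)2 (5 mol%), SPhos (10 mol%), THF, 50 °C
Reagents that add atoms: none
Why: Negishi coupling of a vinyl iodide with a functionalised alkylzinc halide should proceed with retention of the alkene geometry and tolerate the ester, the silyl ether and the allylsilane, so C1 ends cis to C11 and the methyl cis to C8.

Step 4
Reactants: 8 the ethyl ester of step 3; 9 tert-butyl propanoate
Product: 11 tert-butyl (6Z)-7-({[tert-butyl(dimethyl)silyl]oxy}methyl)-2,6-dimethyl-3-oxo-8-[(trimethylsilyl)methyl]nona-6,8-dienoate (racemic at C4), via lithium enolate 10 (not isolated)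
Conditions: 9 and LDA (3 equiv each), THF, −78 °C; then 8, −78 to −20 °C; aq. NH4Cl
Reagents that add atoms: none
Why: Crossed Claisen condensation in which the preformed, excess lithium enolate of the tert-butyl ester acylates on the unhindered ethyl ester and the product is stored as its enolate until work-up; C4 is formed as a racemate and is fixed in step 5.

Step 5
Reactants: 11 the β-keto ester of step 4; 12 (E)-1,2-bis(phenylsulfonyl)ethene
Product: 13 tert-butyl (2S,6Z)-7-({[tert-butyl(dimethyl)silyl]oxy}methyl)-2,6-dimethyl-3-oxo-2-[(E)-2-(phenylsulfonyl)ethenyl]-8-[(trimethylsilyl)methyl]nona-6,8-dienoate (C4 is S)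
Conditions: 12 (1.1 equiv), O-allyl-N-(9-anthracenylmethyl)cinchonidinium or -cinchoninium bromide (10 mol%, pseudoenantiomer chosen for 13), Cs2CO3, toluene–CHCl3 (7:1), −40 °C
Reagents that add atoms: none
Why: Asymmetric nucleophilic vinylic substitution (conjugate addition of the β-keto ester enolate, then loss of sulfinate) under chiral phase-transfer catalysis, in which the ammonium ion pair shields one enolate face and sets the all-carbon C4 centre, while addition–elimination on the E-disulfone should give the E-vinyl sulfone.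

Step 6
Reactants: 13 the triene of step 5
Product: 14 trans-fused Diels–Alder adduct (4S,5S,6R,10R): Δ8(9)-octalin with C3 ketone, axial CO2t-Bu (C19) and equatorial methyl (C18) on C4, C5–H anti to the C10 methyl, equatorial SO2Ph on C6, CH2SiMe3 on C8 and CH2OTBS on C9
Conditions: toluene (0.01 M), BHT (5 mol%), 120 °C, sealed tube
Reagents that add atoms: none
Why: Thermal, concerted but asynchronous [4+2] cycloaddition between the C7=C8–C9=C10 diene and the C5=C6 vinyl sulfone, joined through the C1–C4 tether, forms the C5–C10 and C6–C7 bonds in one operation; the closest known reaction type is the intramolecular Diels–Alder reaction of 1,7,9-decatrienes with a sulfonyl, nitro or ester group on the dienophile terminus. Ring B closes by the cycloaddition itself and ring A closes as the fused six-membered ring spanned by the tether in a chair-like C10–C1–C2–C3–C4–C5 array. The C5/C6 relationship follows from the E-geometry of the dienophile, and the trans C5–H/C10-methyl relationship from the transition state with the tether anti and the sulfonyl group endo; the syn-tether (cis-fused) alternative is further disfavoured because the C11 substituent on C9 clashes with the C1 methylene and the quaternary C4 would sit under the diene. The configuration of C5 and C10 relative to C4 is controlled by the C4 centre: the axial site at C4, which lies on the diene face next to the incoming C10 methyl, should be taken by the flat ester (smaller A-value, no methyl/methyl 1,3-diaxial contact, roughly perpendicular to the C3 carbonyl) while the C18 methyl is equatorial. The step therefore needs trans ring fusion and this facial sense; both rest on substrate conformation and are expected to be useful but not complete, with minor isomers removed by chromatography. The Z-methyl on C10 lowers the rate, which is why an activated dienophile and 120 °C are chosen, below the range where 1,5-hydrogen shift of the diene should compete.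

Step 7
Reactants: 14 the adduct of step 6
Product: 15 (3R,4R,5S,6R,10R)-diol sulfone: as 14 but with equatorial 3-OH and axial C19H2OH
Conditions: LiAlH4, THF, 0 °C to 40 °C; aq. NaOH work-up
Reagents that add atoms: none
Why: LiAlH4 should reduce the C3 ketone by axial hydride attack from the face opposite the axial C19 and C20 groups (as in reductions of 4,4-disubstituted 3-oxo terpenoids), giving the equatorial alcohol cis to C19, and should reduce the ester to the axial primary carbinol while the sulfone stays inert.

Step 8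
Reactants: 15 the diol sulfone of step 7
Product: 16 (3R,4R,5S,10R)-allylsilane diol: trans-fused Δ8(9)-octalin with 3-OH, C19H2OH, CH2SiMe3 on C8 and CH2OTBS on C9
Conditions: 6% Na/Hg, Na2HPO4, MeOH–THF (3:1), −20 to 0 °C
Reagents that add atoms: none
Why: Reductive desulfonylation of a secondary alkyl phenyl sulfone (electron transfer, loss of sulfinate, protonation) turns C6 into CH2, so its configuration is irrelevant, and no β-leaving group is present.

Step 9
Reactants: 16 the allylsilane diol of step 8
Product: 18 (3R,4R,5S,9R,10R)-triol: 3-OH, C19H2OH, C11H2OH, exocyclic C8=C12, via exocyclic alkene silyl ether 17 (not isolated)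
Conditions: TsOH·H2O (0.2 equiv), CH2Cl2–MeOH (4:1), −20 °C to rt
Reagents that add atoms: none
Why: Acid-mediated protodesilylation of the allylsilane (SE2′) should deliver the proton to C9 axially on the face opposite the axial C10 methyl, the β-silyl cation at C8 collapsing to the exocyclic alkene with CH2O equatorial, and the primary silyl ether is then methanolysed in the same flask.

Step 10
Reactants: 18 the triol of step 9; 19 7-hydroxy-2H-chromen-2-one (umbelliferone)
Product: 20 7-{[(1R,4aS,5R,6R,8aR)-6-hydroxy-5-(hydroxymethyl)-5,8a-dimethyl-2-methylidenedecahydronaphthalen-1-yl]methoxy}-2H-chromen-2-one (target)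
Conditions: 19 (1.2 equiv), PPh3, DIAD, THF, 0 °C to rt
Reagents that add atoms: none
Why: Mitsunobu etherification with an acidic phenol should occur by SN2 displacement at C11, the only primary carbinol that is not neopentylic, while the neopentylic C19–OH and the hindered secondary C3–OH are not displaced and no stereocentre is touched.

**Compound list**

1 | but-2-yn-1-ol | CC#CCO | starting material
2 | (2-bromoprop-2-en-1-yl)trimethylsilane | C=C(Br)C[Si](C)(C)C | starting material
3 | [3-(trimethylsilyl)prop-1-en-2-yl]magnesium bromide | C=C([Mg]Br)C[Si](C)(C)C | intermediate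
4 | 3-methyl-4-[3-(trimethylsilyl)prop-1-en-2-yl]-2,5-dihydro-1,2-oxamagnesole (cyclic vinylmagnesium alkoxide) | CC1=C(C(=C)C[Si](C)(C)C)CO[Mg]1 | intermediate
5 | (2Z)-3-iodo-2-[3-(trimethylsilyl)prop-1-en-2-yl]but-2-en-1-ol | I/C(C)=C(\CO)C(=C)C[Si](C)(C)C | intermediate
6 | tert-butyl{[(2Z)-3-iodo-2-[3-(trimethylsilyl)prop-1-en-2-yl]but-2-en-1-yl]oxy}dimethylsilane | I/C(C)=C(\CO[Si](C)(C)C(C)(C)C)C(=C)C[Si](C)(C)C | intermediate
7 | (3-ethoxy-3-oxopropyl)zinc bromide | CCOC(=O)CC[Zn]Br | starting material
8 | ethyl (4Z)-5-({[tert-butyl(dimethyl)silyl]oxy}methyl)-4-methyl-6-[(trimethylsilyl)methyl]hepta-4,6-dienoate | CCOC(=O)CC/C(C)=C(\CO[Si](C)(C)C(C)(C)C)C(=C)C[Si](C)(C)C | intermediate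
9 | tert-butyl propanoate | CCC(=O)OC(C)(C)C | starting material
10 | lithium enolate of tert-butyl propanoate | CC=C(O[Li])OC(C)(C)C | intermediate
11 | tert-butyl (6Z)-7-({[tert-butyl(dimethyl)silyl]oxy}methyl)-2,6-dimethyl-3-oxo-8-[(trimethylsilyl)methyl]nona-6,8-dienoate (racemic at C4) | CC(C)(C)OC(=O)C(C)C(=O)CC/C(C)=C(\CO[Si](C)(C)C(C)(C)C)C(=C)C[Si](C)(C)C | intermediate
12 | (E)-1,2-bis(phenylsulfonyl)ethene | O=S(=O)(/C=C/S(=O)(=O)c1ccccc1)c1ccccc1 | starting material
13 | tert-butyl (2S,6Z)-7-({[tert-butyl(dimethyl)silyl]oxy}methyl)-2,6-dimethyl-3-oxo-2-[(E)-2-(phenylsulfonyl)ethenyl]-8-[(trimethylsilyl)methyl]nona-6,8-dienoate | CC(C)(C)OC(=O)[C@@](C)(/C=C/S(=O)(=O)c1ccccc1)C(=O)CC/C(C)=C(\CO[Si](C)(C)C(C)(C)C)C(=C)C[Si](C)(C)C | intermediate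
14 | (4S,5S,6R,10R) trans-fused adduct: 3-oxo, C19 tert-butyl ester (axial), 6-phenylsulfonyl (equatorial), 8-CH2SiMe3, 9-CH2OTBS, Δ8(9) | C[Si](C)(C)CC=1C[C@@H](S(=O)(=O)c3ccccc3)[C@@H]2[C@](C)(C(=O)OC(C)(C)C)C(=O)CC[C@@]2(C)C=1CO[Si](C)(C)C(C)(C)C | intermediate
15 | (3R,4R,5S,6R,10R) diol sulfone: 3-OH (equatorial), C19H2OH (axial), 6-phenylsulfonyl, 8-CH2SiMe3, 9-CH2OTBS, Δ8(9) | C[Si](C)(C)CC=1C[C@@H](S(=O)(=O)c3ccccc3)[C@@H]2[C@](C)(CO)[C@H](O)CC[C@@]2(C)C=1CO[Si](C)(C)C(C)(C)C | intermediate
16 | (3R,4R,5S,10R) allylsilane diol: 3-OH, C19H2OH, 8-CH2SiMe3, 9-CH2OTBS, Δ8(9) | C[Si](C)(C)CC=1CC[C@@H]2[C@](C)(CO)[C@H](O)CC[C@@]2(C)C=1CO[Si](C)(C)C(C)(C)C | intermediate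
17 | (3R,4R,5S,9R,10R) exocyclic alkene, C11 silyl ether: 3-OH, C19H2OH, C11H2OTBS, C8=C12H2 | C=C1CC[C@@H]2[C@](C)(CO)[C@H](O)CC[C@@]2(C)[C@@H]1CO[Si](C)(C)C(C)(C)C | intermediate
18 | (3R,4R,5S,9R,10R) triol: (1R,2R,4aR,5R,8aS)-1,5-bis(hydroxymethyl)-1,4a-dimethyl-6-methylidenedecahydronaphthalen-2-ol | C=C1CC[C@@H]2[C@](C)(CO)[C@H](O)CC[C@@]2(C)[C@@H]1CO | intermediate
19 | 7-hydroxy-2H-chromen-2-one (umbelliferone) | Oc1ccc2ccc(=O)oc2c1 | starting material
20 | 7-{[(1R,4aS,5R,6R,8aR)-6-hydroxy-5-(hydroxymethyl)-5,8a-dimethyl-2-methylidenedecahydronaphthalen-1-yl]methoxy}-2H-chromen-2-one | C=C1CC[C@@H]2[C@](C)(CO)[C@H](O)CC[C@@]2(C)[C@@H]1COc1ccc2ccc(=O)oc2c1 | target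

**Step count.** Total: 10 steps. Longest linear sequence: 10 steps (from 1).

**Steps most likely to fail**

1. Step 6. The hindered cycloaddition (Z-methyl on the diene terminus, quaternary carbon next to the dienophile) may be too slow at temperatures the diene tolerates, or the syn-tether transition state may compete and erode the trans ring fusion. Fallback, setting out from 11 and returning at 16: the sulfone is replaced by an ester that a Lewis acid can activate at low temperature, where the endo preference is stronger. Conjugate addition of 11 to ethyl propiolate under the ion-pairing catalysis of step 5 (whichever pseudoenantiomer leads to the 2S adduct), with iodine-catalysed equilibration to the E-isomer, should give tert-butyl (2S,6Z)-7-({[tert-butyl(dimethyl)silyl]oxy}methyl)-2-[(E)-3-ethoxy-3-oxoprop-1-en-1-yl]-2,6-dimethyl-3-oxo-8-[(trimethylsilyl)methyl]nona-6,8-dienoate F1. Me2AlCl in CH2Cl2 at −20 °C should promote the intramolecular Diels–Alder reaction to the trans-fused C6 ethyl ester adduct F2. LiOH in aqueous THF cleaves only the secondary ethyl ester to give the C6 carboxylic acid F3. Barton decarboxylation (N-hydroxypyridine-2-thione, DCC; then t-BuSH, light) gives the C6-unsubstituted keto ester F4, and LiAlH4 as in step 7 leads to 16.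

2. Step 5. Enantiofacial discrimination in the ion pair of an acyclic β-keto ester enolate may be low. Fallback, setting out from 11 and returning at 13: an auxiliary replaces the catalyst. Condensation of 11 with (S)-1-phenylethylamine (TsOH cat., toluene, water removal) gives the hydrogen-bonded Z β-enamino ester F5. Its Michael addition to 12 in THF with loss of benzenesulfinic acid gives the α-vinylated ketimine F6, which aqueous acetic acid hydrolyses to 13; the antipodal amine is used if the sense requires it.

3. Step 10. The neopentylic C19 hydroxyl or the 1,3-diol unit may be activated competitively (cyclic phosphorane or ether formation), so that the etherification is not clean at C11. Fallback, setting out from 18 and returning at 20: the diol is masked first. 2,2-Dimethoxypropane with PPTS in CH2Cl2 should convert only the 1,3-diol of 18 into the 3,19-acetonide F7. Mitsunobu coupling of F7 with 19 gives the acetonide-protected aryl ether F8, and 80% aqueous acetic acid at rt releases 20.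

**Further compounds**

F1 | step 6 | tert-butyl (2S,6Z)-7-({[tert-butyl(dimethyl)silyl]oxy}methyl)-2-[(E)-3-ethoxy-3-oxoprop-1-en-1-yl]-2,6-dimethyl-3-oxo-8-[(trimethylsilyl)methyl]nona-6,8-dienoate | CC(C)(C)OC(=O)[C@@](C)(/C=C/C(=O)OCC)C(=O)CC/C(C)=C(\CO[Si](C)(C)C(C)(C)C)C(=C)C[Si](C)(C)C
F2 | step 6 | (4S,5S,6R,10R) trans-fused adduct with equatorial CO2Et on C6 (otherwise as 14) | C[Si](C)(C)CC=1C[C@@H](C(=O)OCC)[C@@H]2[C@](C)(C(=O)OC(C)(C)C)C(=O)CC[C@@]2(C)C=1CO[Si](C)(C)C(C)(C)C
F3 | step 6 | (4S,5S,6R,10R) C6 carboxylic acid of F2 | C[Si](C)(C)CC=1C[C@@H](C(=O)O)[C@@H]2[C@](C)(C(=O)OC(C)(C)C)C(=O)CC[C@@]2(C)C=1CO[Si](C)(C)C(C)(C)C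
F4 | step 6 | (4S,5S,10R) keto ester: 14 without the C6 substituent | C[Si](C)(C)CC=1CC[C@@H]2[C@](C)(C(=O)OC(C)(C)C)C(=O)CC[C@@]2(C)C=1CO[Si](C)(C)C(C)(C)C
F5 | step 5 | Z β-enamino ester of 11 with (S)-1-phenylethylamine | CC(C)(C)OC(=O)/C(C)=C(\N[C@@H](C)c1ccccc1)CC/C(C)=C(\CO[Si](C)(C)C(C)(C)C)C(=C)C[Si](C)(C)C
F6 | step 5 | N-[(S)-1-phenylethyl] ketimine of 13 | CC(C)(C)OC(=O)[C@@](C)(/C=C/S(=O)(=O)c1ccccc1)C(=N[C@@H](C)c1ccccc1)CC/C(C)=C(\CO[Si](C)(C)C(C)(C)C)C(=C)C[Si](C)(C)C
F7 | step 10 | 3,19-O-isopropylidene derivative of 18 (C11–OH free) | C=C1CC[C@@H]2[C@](C)(COC(C)(C)O3)[C@H]3CC[C@@]2(C)[C@@H]1CO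
F8 | step 10 | 3,19-O-isopropylidene derivative of 20 | C=C1CC[C@@H]2[C@](C)(COC(C)(C)O3)[C@H]3CC[C@@]2(C)[C@@H]1COc1ccc2ccc(=O)oc2c1
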